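The runs are simulated on assumed constants, and the scatter is random.

**Blue constant.** The constant carried here is read from the blue run, whose charge the set-ups below repeat.

| setting | blue | violet | green | amber | west | south-east | north-west | north |
|---|---|---|---|---|---|---|---|---|
| starting material | 0.12 M | 0.12 M | 0.12 M | 0.18 M | 0.12 M | 0.12 M | 0.12 M | 0.12 M |
| second substrate | 0.60 M | 0.60 M | 0.60 M | 0.60 M | 0.600 M | 0.600 M | 0.600 M | 0.600 M (fed, over 24.0 h) |
| free enzyme | 12 µM | 6 µM | 9 µM | 12 µM | 12 µM | 12 µM | 12 µM | 12 µM |
| remark | run made earlier | run made earlier | run made earlier | run made earlier | a single well-mixed tank run continuously and read at steady state, 300 h in it on average | everything together in a closed stirred flask, run for 30 h | one stirred flow tank at steady state, fed with the mixture as stated, mean residence time 30 h | all but second substrate at the start; second substrate goes in evenly over 24.0 h, the run ends at 30 h |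
| time |  |  |  |  |  | 30 h |  | 30 h |

| run | time / h | target / % | starting material / % |
|---|---|---|---|
| blue | 1.33 | 7.4 | 94.3 |
| blue | 2.00 | 10.0 | 90.4 |
| blue | 3.00 | 15.0 | 84.6 |
| blue | 5.00 | 23.0 | 77.1 |
| blue | 8.00 | 33.7 | 66.3 |
| blue | 12.0 | 45.0 | 55.2 |
| blue | 20.0 | 62.7 | 37.6 |
| violet | 1.33 | 3.5 | 95.5 |
| violet | 4.00 | 10.0 | 89.7 |
| violet | 6.00 | 14.3 | 85.8 |
| violet | 10.0 | 22.3 | 76.7 |
| violet | 15.0 | 32.0 | 69.0 |
| violet | 20.0 | 38.3 | 61.6 |
| violet | 25.0 | 45.8 | 54.1 |
| green | 3.00 | 11.3 | 88.4 |
| green | 6.00 | 20.3 | 79.4 |
| green | 10.0 | 32.0 | 67.6 |
| green | 15.0 | 43.1 | 56.5 |
| green | 20.0 | 52.2 | 46.7 |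
| green | 25.0 | 59.1 | 39.9 |
| amber | 5.00 | 16.0 | 83.2 |
| amber | 10.0 | 28.6 | 71.0 |
| amber | 15.0 | 38.8 | 61.3 |
| amber | 20.0 | 46.4 | 53.3 |
| amber | 25.0 | 53.9 | 46.9 |

(standard deviation of a reading: 0.5 percentage points)

- the stated concentrations are those of everything mixed, before any reaction; amounts are the same in each set-up
- the analysis behind the earlier runs scatters by 0.5 percentage points, standard deviation
- the feed brings no volume worth counting
- the earlier runs were made in a closed, stirred flask

- order of the set-ups by the amount of target at the outlet or at the end, in percent of the starting material put in, highest first (west / south-east / north-west / north)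
- amount of target at the outlet or at the end, in percent of the starting material put in, west
- amount of target at the outlet or at the end, in percent of the starting material put in, south-east
- amount of target at the outlet or at the end, in percent of the starting material put in, north-west
- amount of target at the outlet or at the end, in percent of the starting material put in, north

**Reading it.** Blue keeps 37.6% of its starting material at 20.0 h, so a first-order reading gives 0.0489 h⁻¹. If second substrate goes one for one with starting material, each unit of conversion costs 0.200 of its charge, and over that span it averages about 0.938 of its charge. Dividing by this gives 0.0522 h⁻¹, the full-charge constant: the first-order loss of starting material with second substrate at its whole charge.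

**Bench rule.** Second substrate is charged in excess, so the bench treats a tank as pseudo-first-order. The tank number is the full-charge constant times the mean residence time, and the fraction converted is that number divided by one more than itself. North-west has 1.56, giving 0.610; west has 15.6, giving 0.940.

**Going round.** Those answers go back in. At 0.610 converted, north-west holds 0.878 of its second substrate, so its tank number shrinks and the conversion falls to 0.579. Another round stays at 0.580. West, treated the same way, comes to 0.927.

**The border.** Going round repairs the excess but not the time. Violet's last reading stands at 25.0 h; north-west's residence time is 1.20 times that, and west's is 12.0 times. West's figure is therefore an extrapolation of the constant, not a reading.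

**The forecast.** It gave 91% for west, 75.5% for south-east, 58% for north-west and 58% for north, in the order west > south-east > north-west > north, its west figure set lower than the reckoning here for “possible equilibrium or enzyme decay, untested”.

**The flask.** West gives 84.2%, south-east 76.5%, north-west 55.2% and north 62.2%, in the order west > south-east > north > north-west.

    second substrate + loaded enzyme ⇌ second complex (K = 0.668 M⁻¹, k = 2850 M⁻¹ min⁻¹)
    starting material + free enzyme ⇌ first complex (K = 8.97 M⁻¹, k = 27100 M⁻¹ min⁻¹)
    first complex ⇌ loaded enzyme + first product (K = 0.107 M, k = 58.7 min⁻¹)
    second complex → free enzyme + target (k = 44.8 min⁻¹)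
    first product + first complex → spent catalyst (k = 0.0101 M⁻¹ min⁻¹)

**The tanks.** West's outlet still holds 15.8% of its starting material, while the one-step fit, first order in starting material, second substrate and free enzyme, gives 91.9% target there. Run backwards through the same tank balance, north-west's result returns 0.0461 h⁻¹, which is 0.883 of the full-charge constant, and west's returns 0.0214 h⁻¹, which is 0.410 of it.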